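**Plan**

- Lobatin B (germacrane numbering) has an ether oxygen joining C3 and C10 across the ten-membered carbocycle, with C1 oxygenated next to the quaternary C10. This is the imprint of a C3 ketone oxygen opening a 1,10-epoxide at C10, so the retrosynthesis takes C1=O back to C1–OH and cuts the C10–O bond of the furanone ring, arriving at a 1,10-epoxy-3-oxogermacr-4Z-en-12,6-olide.
- Further cuts: C3–C4 (Nozaki–Hiyama–Kishi ring closure), C6–C7 together with the lactone C12–O bond (allylboration/lactonisation with (Z)-3-iodobut-2-enal), C11–C13 (boronate alkylation), C1–C2 and C10–C14 (carboalumination/ethylene oxide).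
- Forward: the C7–C10 chain of L-threonate is extended to the 1(10)E alkene and C3, then to an ynoate and a stereodefined allylboronate. The γ-lactone ring forms first, then the epoxide, then the ten-membered ring, then the bridging dihydrofuran ring, and last the furanone carbonyl.
- Stereochemistry: C8 and C9 come from the chiral pool (L-tartrate series). C6 and C7 come from a chair allylboration (anti adduct, hence trans-lactone; face set by C8). The 1,10-epoxide comes from a reagent-controlled Shi epoxidation, and C10 of the target from inversion in the key step.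
- Alkene geometry: 1(10)E from syn-carboalumination, 4Z from hydroalumination–iodination of but-2-yn-1-ol.

Key step: step 21

Assumption: methyl 3,4-O-isopropylidene-L-threonate (the mono-reduced, acetonide-protected member of the L-tartrate family) is a purchasable chiral-pool ester; its two stereocentres become C9 and C8.
Abbreviations: TBS = tert-butyldimethylsilyl, TES = triethylsilyl, PMB = 4-methoxybenzyl, Bpin = 4,4,5,5-tetramethyl-1,3,2-dioxaborolan-2-yl. CIP descriptors with germacrane locants change with substituent priorities, not with geometry.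

**Route**

Step 1
Reactants: 1 methyl 3,4-O-isopropylidene-L-threonate
Product: 2 methyl (2R)-2-(tert-butyldimethylsilyloxy)-2-[(4S)-2,2-dimethyl-1,3-dioxolan-4-yl]acetate
Conditions: TBSCl, imidazole, DMF, rt
Reagents that add atoms: tert-butyldimethylsilyl chloride CC(C)(C)[Si](C)(C)Cl
Why: Imidazole-promoted silylation of the only free hydroxyl puts on O9 a group that should survive every basic, reducing and mildly acidic step up to the last one, without touching a stereocentre.

Step 2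
Reactants: 2 methyl (2R)-2-(tert-butyldimethylsilyloxy)-2-[(4S)-2,2-dimethyl-1,3-dioxolan-4-yl]acetate
Product: 4 (4S)-4-[(1S)-1-(tert-butyldimethylsilyloxy)prop-2-yn-1-yl]-2,2-dimethyl-1,3-dioxolane, via aldehyde 3 (not isolated)
Conditions: i-Bu2AlH, CH2Cl2, −78 °C; then MeOH, K2CO3, dimethyl (1-diazo-2-oxopropyl)phosphonate, −78 °C → rt
Reagents that add atoms: dimethyl (1-diazo-2-oxopropyl)phosphonate COP(=O)(OC)C(=[N+]=[N-])C(C)=O
Why: One-pot partial ester reduction and Ohira–Bestmann (Seyferth–Gilbert) homologation turns the ester carbon into C10 of a terminal alkyne and brings in C1 without isolating the epimerisable α-silyloxy aldehyde.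

Step 3
Reactants: 4 (4S)-4-[(1S)-1-(tert-butyldimethylsilyloxy)prop-2-yn-1-yl]-2,2-dimethyl-1,3-dioxolane
Product: 7 (3E,5S)-5-(tert-butyldimethylsilyloxy)-5-[(4S)-2,2-dimethyl-1,3-dioxolan-4-yl]-4-methylpent-3-en-1-ol, via alkenyldimethylalane 5 (not isolated), via lithium alkenylalanate 6 (not isolated)
Conditions: Me3Al, Cp2ZrCl2 (0.25 equiv), CH2Cl2, 0 °C → rt; evaporate, hexane–THF; n-BuLi, −78 °C; ethylene oxide, −78 → 0 °C
Reagents that add atoms: trimethylaluminium C[Al](C)C; ethylene oxide C1CO1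
Why: Zirconium-catalysed Negishi carboalumination adds methyl (C14) and aluminium syn across the alkyne with methyl on the internal carbon, and the derived alanate opens ethylene oxide with retention at the alkenyl carbon, so the 1(10)E geometry follows from the syn addition while C2 and C3 are attached.

Step 4
Reactants: 7 (3E,5S)-5-(tert-butyldimethylsilyloxy)-5-[(4S)-2,2-dimethyl-1,3-dioxolan-4-yl]-4-methylpent-3-en-1-ol
Product: 8 (4S)-4-[(1S,2E)-1-(tert-butyldimethylsilyloxy)-5-(4-methoxybenzyloxy)-2-methylpent-2-en-1-yl]-2,2-dimethyl-1,3-dioxolane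
Conditions: NaH, PMBCl, n-Bu4NI (cat.), THF–DMF, 0 °C → rt
Reagents that add atoms: 4-methoxybenzyl chloride COc1ccc(CCl)cc1
Why: Williamson etherification gives a C3 ether that is orthogonal to the silyl ethers and can later be removed oxidatively beside the epoxide.

Step 5
Reactants: 8 (4S)-4-[(1S,2E)-1-(tert-butyldimethylsilyloxy)-5-(4-methoxybenzyloxy)-2-methylpent-2-en-1-yl]-2,2-dimethyl-1,3-dioxolane
Product: 9 (2S,3S,4E)-3-(tert-butyldimethylsilyloxy)-7-(4-methoxybenzyloxy)-4-methylhept-4-ene-1,2-diol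
Conditions: PPTS, MeOH, 40 °C
Reagents that add atoms: none
Why: Acid-catalysed transketalisation to methanol removes the terminal acetonide while the hindered secondary TBS ether and the PMB ether should stay.

Step 6
Reactants: 9 (2S,3S,4E)-3-(tert-butyldimethylsilyloxy)-7-(4-methoxybenzyloxy)-4-methylhept-4-ene-1,2-diol
Product: 10 (2S,3S,4E)-3-(tert-butyldimethylsilyloxy)-7-(4-methoxybenzyloxy)-4-methyl-1,2-bis(triethylsilyloxy)hept-4-ene
Conditions: Et3SiCl, imidazole, DMAP (cat.), CH2Cl2, 0 °C → rt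
Reagents that add atoms: chlorotriethylsilane CC[Si](CC)(CC)Cl
Why: Exhaustive silylation prepares the primary/secondary differentiation of the next step and leaves on O8 a silyl ether that can later be cleaved beside TBS.

Step 7
Reactants: 10 (2S,3S,4E)-3-(tert-butyldimethylsilyloxy)-7-(4-methoxybenzyloxy)-4-methyl-1,2-bis(triethylsilyloxy)hept-4-ene
Product: 11 (2R,3S,4E)-3-(tert-butyldimethylsilyloxy)-7-(4-methoxybenzyloxy)-4-methyl-2-(triethylsilyloxy)hept-4-enal
Conditions: (COCl)2, DMSO, CH2Cl2, −78 → −30 °C; Et3N, −78 °C → 0 °C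
Reagents that add atoms: none
Why: Under Swern conditions a primary triethylsilyl ether is cleaved by the chlorosulfonium salt and oxidised in the same pot while secondary silyl ethers are inert, and the cold amine work-up should keep the α-silyloxy centre C8 intact.

Step 8
Reactants: 11 (2R,3S,4E)-3-(tert-butyldimethylsilyloxy)-7-(4-methoxybenzyloxy)-4-methyl-2-(triethylsilyloxy)hept-4-enal
Product: 12 (3S,4S,5E)-1,1-dibromo-4-(tert-butyldimethylsilyloxy)-8-(4-methoxybenzyloxy)-5-methyl-3-(triethylsilyloxy)octa-1,5-diene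
Conditions: CBr4, PPh3, Et3N, CH2Cl2, 0 °C
Reagents that add atoms: carbon tetrabromide BrC(Br)(Br)Br
Why: Corey–Fuchs dibromo-olefination (Wittig reaction of the dibromomethylidene ylide), buffered with amine so that the silyl ethers survive, adds the future C11.

Step 9
Reactants: 12 (3S,4S,5E)-1,1-dibromo-4-(tert-butyldimethylsilyloxy)-8-(4-methoxybenzyloxy)-5-methyl-3-(triethylsilyloxy)octa-1,5-diene
Product: 14 methyl (4S,5S,6E)-5-(tert-butyldimethylsilyloxy)-9-(4-methoxybenzyloxy)-6-methyl-4-(triethylsilyloxy)non-6-en-2-ynoate, via lithium acetylide 13 (not isolated)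
Conditions: n-BuLi (2.1 equiv), THF, −78 °C; ClCO2Me, −78 → 0 °C
Reagents that add atoms: methyl chloroformate COC(=O)Cl
Why: Second stage of the Corey–Fuchs sequence (bromine–lithium exchange, Fritsch–Buttenberg–Wiechell shift, deprotonation) gives the acetylide, which is C-acylated by the chloroformate to install C12.

Step 10
Reactants: 14 methyl (4S,5S,6E)-5-(tert-butyldimethylsilyloxy)-9-(4-methoxybenzyloxy)-6-methyl-4-(triethylsilyloxy)non-6-en-2-ynoate
Product: 16 methyl (2Z,4S,5S,6E)-5-(tert-butyldimethylsilyloxy)-9-(4-methoxybenzyloxy)-6-methyl-2-[(4,4,5,5-tetramethyl-1,3,2-dioxaborolan-2-yl)methyl]-4-(triethylsilyloxy)nona-2,6-dienoate, via C11 vinylalane 15 (not isolated)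
Conditions: i-Bu2AlH, HMPA, THF, 0 °C; then ICH2Bpin, 0 °C → rt
Reagents that add atoms: 2-(iodomethyl)-4,4,5,5-tetramethyl-1,3,2-dioxaborolane CC1(C)OB(CI)OC1(C)C
Why: Conjugate hydroalumination of the ynoate by the i-Bu2AlH–HMPA complex is a syn addition and the α-alumino acrylate is alkylated by the iodomethylboronate with retention, so C8 ends up cis to the ester and trans to CH2B, the geometry an anti-selective allylboration needs, and C13 is in place.

Step 11
Reactants: 17 but-2-yn-1-ol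
Product: 19 (2Z)-3-iodobut-2-en-1-ol, via cyclic alkenylalanate 18 (not isolated)
Conditions: NaAlH2(OCH2CH2OMe)2, Et2O, 0 °C → rt; then I2, THF, −78 °C
Reagents that add atoms: iodine [I][I]
Why: Alkoxide-directed trans-hydroalumination of the propargylic alcohol places aluminium on the distal alkyne carbon in a five-membered ring and iodinolysis with retention gives the Z iodide, which fixes the later 4Z geometry.

Step 12
Reactants: 19 (2Z)-3-iodobut-2-en-1-ol
Product: 20 (2Z)-3-iodobut-2-enal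
Conditions: MnO2, CH2Cl2, rt, dark
Reagents that add atoms: none
Why: Neutral allylic oxidation with MnO2 should not isomerise the Z iodoalkene if the aldehyde is kept from light and used at once.

Step 13
Reactants: 16 methyl (2Z,4S,5S,6E)-5-(tert-butyldimethylsilyloxy)-9-(4-methoxybenzyloxy)-6-methyl-2-[(4,4,5,5-tetramethyl-1,3,2-dioxaborolan-2-yl)methyl]-4-(triethylsilyloxy)nona-2,6-dienoate; 20 (2Z)-3-iodobut-2-enal
Product: 22 (6S,7S,8S,9S,1(10)E,4Z)-9-(tert-butyldimethylsilyloxy)-4-iodo-3-(4-methoxybenzyloxy)-8-(triethylsilyloxy)-3,4-secogermacra-1(10),4,11(13)-trien-12,6-olide, via C6 pinacol borate 21 (not isolated)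
Conditions: Sc(OTf)3 (10 mol %), toluene, 0 °C → rt; then PPTS (cat.), 40 °C
Reagents that add atoms: none
Why: Lewis-acid-catalysed allylboration through a closed chair transition state with C8 pseudo-equatorial gives the anti C6–C7 adduct, which lactonises to the trans α-methylene-γ-lactone; A(1,3) strain with the cis ester holds H8 in the alkene plane, so the aldehyde should add to C7 anti to the bulky C9 branch, setting C7 and, through the chair, C6.

Step 14
Reactants: 22 (6S,7S,8S,9S,1(10)E,4Z)-9-(tert-butyldimethylsilyloxy)-4-iodo-3-(4-methoxybenzyloxy)-8-(triethylsilyloxy)-3,4-secogermacra-1(10),4,11(13)-trien-12,6-olide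
Product: 23 (6S,7R,8S,9S,1(10)E,4Z)-9-(tert-butyldimethylsilyloxy)-8-hydroxy-4-iodo-3-(4-methoxybenzyloxy)-3,4-secogermacra-1(10),4,11(13)-trien-12,6-olide
Conditions: PPTS, MeOH–CH2Cl2, 0 °C → rt
Reagents that add atoms: none
Why: Mild acid solvolysis cleaves the secondary triethylsilyl ether much faster than the TBS ether, freeing O8 only (same geometry at C7, descriptor changed by priority).

Step 15
Reactants: 23 (6S,7R,8S,9S,1(10)E,4Z)-9-(tert-butyldimethylsilyloxy)-8-hydroxy-4-iodo-3-(4-methoxybenzyloxy)-3,4-secogermacra-1(10),4,11(13)-trien-12,6-olide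
Product: 24 (6S,7S,8S,9S,1(10)E,4Z)-9-(tert-butyldimethylsilyloxy)-4-iodo-3-(4-methoxybenzyloxy)-8-(3-methylbutanoyloxy)-3,4-secogermacra-1(10),4,11(13)-trien-12,6-olide
Conditions: (Me2CHCH2CO)2O, Et3N, DMAP (cat.), CH2Cl2, 0 °C
Reagents that add atoms: 3-methylbutanoic anhydride CC(C)CC(=O)OC(=O)CC(C)C
Why: DMAP-catalysed acylation installs the isovalerate on O8, run cold and short so that the free C8 hydroxyl does not translactonise onto C12.

Step 16
Reactants: 24 (6S,7S,8S,9S,1(10)E,4Z)-9-(tert-butyldimethylsilyloxy)-4-iodo-3-(4-methoxybenzyloxy)-8-(3-methylbutanoyloxy)-3,4-secogermacra-1(10),4,11(13)-trien-12,6-olide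
Product: 25 (1S,6S,7S,8S,9R,10R,4Z)-9-(tert-butyldimethylsilyloxy)-1,10-epoxy-4-iodo-3-(4-methoxybenzyloxy)-8-(3-methylbutanoyloxy)-3,4-secogermacra-4,11(13)-dien-12,6-olide
Conditions: 1,2:4,5-di-O-isopropylidene-β-L-erythro-2,3-hexodiulo-2,6-pyranose (L-fructose-derived Shi ketone, 0.3–0.5 equiv), Oxone, K2CO3, n-Bu4NHSO4, MeCN–CH2(OMe)2–aq. Na2B4O7 buffer, 0 °C
Reagents that add atoms: potassium peroxymonosulfate KHSO5 (from Oxone) [K+].[O-]S(=O)(=O)OO
Why: Shi asymmetric epoxidation (chiral dioxirane, spiro transition state) attacks only the electron-rich E-trisubstituted alkene, and the L-fructose-derived ketone is the enantiomer that delivers oxygen to the face giving the (1S,10R)-epoxide with C10–O syn (threo) to the C9 silyloxy group, the isomer that a hydroxyl-directed vanadium or titanium epoxidation from a free C9–OH (erythro-selective here) would not give.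

Step 17
Reactants: 25 (1S,6S,7S,8S,9R,10R,4Z)-9-(tert-butyldimethylsilyloxy)-1,10-epoxy-4-iodo-3-(4-methoxybenzyloxy)-8-(3-methylbutanoyloxy)-3,4-secogermacra-4,11(13)-dien-12,6-olide
Product: 26 (1S,6S,7S,8S,9R,10R,4Z)-9-(tert-butyldimethylsilyloxy)-1,10-epoxy-3-hydroxy-4-iodo-8-(3-methylbutanoyloxy)-3,4-secogermacra-4,11(13)-dien-12,6-olide
Conditions: DDQ, CH2Cl2–pH 7 buffer, 0 °C
Reagents that add atoms: none
Why: Oxidative PMB cleavage in buffered wet dichloromethane should leave epoxide, silyl ether, both esters and the alkenyl iodide untouched.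

Step 18
Reactants: 26 (1S,6S,7S,8S,9R,10R,4Z)-9-(tert-butyldimethylsilyloxy)-1,10-epoxy-3-hydroxy-4-iodo-8-(3-methylbutanoyloxy)-3,4-secogermacra-4,11(13)-dien-12,6-olide
Product: 27 (1S,6S,7S,8S,9R,10R,4Z)-9-(tert-butyldimethylsilyloxy)-1,10-epoxy-4-iodo-8-(3-methylbutanoyloxy)-3-oxo-3,4-secogermacra-4,11(13)-dien-12,6-olide
Conditions: Dess–Martin periodinane, NaHCO3, CH2Cl2, 0 °C; used crude
Reagents that add atoms: none
Why: Buffered Dess–Martin oxidation gives the β,γ-epoxy aldehyde without the base that would trigger β-elimination to a γ-hydroxy enal.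

Step 19
Reactants: 27 (1S,6S,7S,8S,9R,10R,4Z)-9-(tert-butyldimethylsilyloxy)-1,10-epoxy-4-iodo-8-(3-methylbutanoyloxy)-3-oxo-3,4-secogermacra-4,11(13)-dien-12,6-olide
Product: 28 (1S,6R,7S,8S,9R,10R,4Z)-9-(tert-butyldimethylsilyloxy)-1,10-epoxy-3-hydroxy-8-(3-methylbutanoyloxy)germacra-4,11(13)-dien-12,6-olide (C3 epimers)
Conditions: CrCl2 (10 equiv), NiCl2 (0.1 equiv), DMSO–THF, rt, 0.003 M (slow addition)
Reagents that add atoms: none
Why: Nozaki–Hiyama–Kishi reaction (zerovalent nickel inserts into the alkenyl iodide, transmetallation to chromium, addition of the alkenylchromium to the aldehyde) closes the ten-membered carbocycle at C3–C4 with retention of the 4Z geometry and tolerates lactone, ester and epoxide; the C3 epimers converge in the next step.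

Step 20
Reactants: 28 (1S,6R,7S,8S,9R,10R,4Z)-9-(tert-butyldimethylsilyloxy)-1,10-epoxy-3-hydroxy-8-(3-methylbutanoyloxy)germacra-4,11(13)-dien-12,6-olide
Product: 29 (1S,6R,7S,8S,9R,10R,4Z)-9-(tert-butyldimethylsilyloxy)-1,10-epoxy-8-(3-methylbutanoyloxy)-3-oxogermacra-4,11(13)-dien-12,6-olide
Conditions: Dess–Martin periodinane, NaHCO3, CH2Cl2, 0 °C
Reagents that add atoms: none
Why: Dess–Martin oxidation of the allylic alcohol gives the Z-enone, the buffer preventing premature acid-mediated opening of the epoxide.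

Step 21
Reactants: 29 (1S,6R,7S,8S,9R,10R,4Z)-9-(tert-butyldimethylsilyloxy)-1,10-epoxy-8-(3-methylbutanoyloxy)-3-oxogermacra-4,11(13)-dien-12,6-olide
Product: 31 (1S,6R,7S,8S,9R,10S,4Z)-9-(tert-butyldimethylsilyloxy)-3,10-epoxy-1-hydroxy-8-(3-methylbutanoyloxy)germacra-2,4,11(13)-trien-12,6-olide, via dienyl oxocarbenium ion 30 (not isolated)
Conditions: CSA (0.1–0.2 equiv), CH2Cl2, 4 Å MS, −20 → 0 °C; Et3N quench
Reagents that add atoms: none
Why: This is the acid-catalysed cyclisation of a β,γ-epoxy ketone (the reaction type behind the classical route from β,γ-epoxy ketones to 3-hydroxy-2,3-dihydrofurans and furans, here run across the ring like the transannular epoxide openings of germacranolides): the protonated epoxide is attacked at the tertiary C10 by the C3 carbonyl oxygen, and the dienyl oxocarbenium ion 30 loses a C2 proton to give the cyclic enol ether with C1 released as a secondary alcohol. The 2,3-dihydrofuran ring (O, C3, C2, C1, C10), which is the oxygen bridge of the target, closes by a 5-endo epoxide opening, viable because the breaking C10–O bond sits on a fully substituted, cation-stabilising carbon and the ten-membered ring should hold the carbonyl oxygen behind that bond. The one new stereocentre, C10, follows from the (10R)-epoxide carbon set in step 16 by inversion, the oxygen entering anti to the departing epoxide oxygen, while C1 keeps its C–O bond and configuration. The step needs attack at C10 in preference to C1 and to a 1,2-shift from C9 (semipinacol): attack at C1 would close an oxetane, the oxygen substituents on C9 and C8 disfavour a free C10 cation so that opening should stay concerted with oxygen participation, and the silyl ether removes the C9 hydroxyl as a competing nucleophile. Catalytic acid in an aprotic solvent at low temperature with an amine quench should spare the silyl ether and the acid-labile allylic carbinol of the product, which cannot dehydrate to a furan because C10 is quaternary.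

Step 22
Reactants: 31 (1S,6R,7S,8S,9R,10S,4Z)-9-(tert-butyldimethylsilyloxy)-3,10-epoxy-1-hydroxy-8-(3-methylbutanoyloxy)germacra-2,4,11(13)-trien-12,6-olide
Product: 32 (6R,7S,8S,9R,10R,4Z)-9-(tert-butyldimethylsilyloxy)-3,10-epoxy-8-(3-methylbutanoyloxy)-1-oxogermacra-2,4,11(13)-trien-12,6-olide
Conditions: Dess–Martin periodinane, NaHCO3, CH2Cl2, 0 °C → rt
Reagents that add atoms: none
Why: Dess–Martin oxidation of the carbinol next to the enol ether gives the 3(2H)-furanone, a stable vinylogous ester, and so removes the acid-sensitive allylic alcohol.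

Step 23
Reactants: 32 (6R,7S,8S,9R,10R,4Z)-9-(tert-butyldimethylsilyloxy)-3,10-epoxy-8-(3-methylbutanoyloxy)-1-oxogermacra-2,4,11(13)-trien-12,6-olide
Product: 33 lobatin B
Conditions: HF·pyridine, pyridine, THF, 0 °C → rt
Reagents that add atoms: none
Why: Desilylation with HF·pyridine is acidic and non-nucleophilic, so the C9 hydroxyl should be freed without acyl migration from O8 or addition to the methylene lactone.

**Compound list**

1 | methyl 3,4-O-isopropylidene-L-threonate, methyl (2R)-2-[(4S)-2,2-dimethyl-1,3-dioxolan-4-yl]-2-hydroxyacetate | COC(=O)[C@H](O)[C@@H]1COC(C)(C)O1 | starting material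
2 | methyl (2R)-2-(tert-butyldimethylsilyloxy)-2-[(4S)-2,2-dimethyl-1,3-dioxolan-4-yl]acetate | COC(=O)[C@H](O[Si](C)(C)C(C)(C)C)[C@@H]1COC(C)(C)O1 | intermediate
3 | (2R)-2-(tert-butyldimethylsilyloxy)-2-[(4S)-2,2-dimethyl-1,3-dioxolan-4-yl]acetaldehyde | O=C[C@H](O[Si](C)(C)C(C)(C)C)[C@@H]1COC(C)(C)O1 | intermediate (not isolated)
4 | (4S)-4-[(1S)-1-(tert-butyldimethylsilyloxy)prop-2-yn-1-yl]-2,2-dimethyl-1,3-dioxolane | C#C[C@H](O[Si](C)(C)C(C)(C)C)[C@@H]1COC(C)(C)O1 | intermediate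
5 | [(1E,3S)-3-(tert-butyldimethylsilyloxy)-3-[(4S)-2,2-dimethyl-1,3-dioxolan-4-yl]-2-methylprop-1-en-1-yl]dimethylalumane | C[Al](C)/C=C(\C)[C@H](O[Si](C)(C)C(C)(C)C)[C@@H]1COC(C)(C)O1 | intermediate (not isolated)
6 | lithium butyl[(1E,3S)-3-(tert-butyldimethylsilyloxy)-3-[(4S)-2,2-dimethyl-1,3-dioxolan-4-yl]-2-methylprop-1-en-1-yl]dimethylalanate | [Li+].CCCC[Al-](C)(C)/C=C(\C)[C@H](O[Si](C)(C)C(C)(C)C)[C@@H]1COC(C)(C)O1 | intermediate (not isolated)
7 | (3E,5S)-5-(tert-butyldimethylsilyloxy)-5-[(4S)-2,2-dimethyl-1,3-dioxolan-4-yl]-4-methylpent-3-en-1-ol | OCC/C=C(\C)[C@H](O[Si](C)(C)C(C)(C)C)[C@@H]1COC(C)(C)O1 | intermediate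
8 | (4S)-4-[(1S,2E)-1-(tert-butyldimethylsilyloxy)-5-(4-methoxybenzyloxy)-2-methylpent-2-en-1-yl]-2,2-dimethyl-1,3-dioxolane | COc1ccc(COCC/C=C(\C)[C@H](O[Si](C)(C)C(C)(C)C)[C@@H]2COC(C)(C)O2)cc1 | intermediate
9 | (2S,3S,4E)-3-(tert-butyldimethylsilyloxy)-7-(4-methoxybenzyloxy)-4-methylhept-4-ene-1,2-diol | COc1ccc(COCC/C=C(\C)[C@H](O[Si](C)(C)C(C)(C)C)[C@@H](O)CO)cc1 | intermediate
10 | (2S,3S,4E)-3-(tert-butyldimethylsilyloxy)-7-(4-methoxybenzyloxy)-4-methyl-1,2-bis(triethylsilyloxy)hept-4-ene | COc1ccc(COCC/C=C(\C)[C@H](O[Si](C)(C)C(C)(C)C)[C@@H](O[Si](CC)(CC)CC)CO[Si](CC)(CC)CC)cc1 | intermediate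
11 | (2R,3S,4E)-3-(tert-butyldimethylsilyloxy)-7-(4-methoxybenzyloxy)-4-methyl-2-(triethylsilyloxy)hept-4-enal | COc1ccc(COCC/C=C(\C)[C@H](O[Si](C)(C)C(C)(C)C)[C@@H](O[Si](CC)(CC)CC)C=O)cc1 | intermediate
12 | (3S,4S,5E)-1,1-dibromo-4-(tert-butyldimethylsilyloxy)-8-(4-methoxybenzyloxy)-5-methyl-3-(triethylsilyloxy)octa-1,5-diene | COc1ccc(COCC/C=C(\C)[C@H](O[Si](C)(C)C(C)(C)C)[C@@H](O[Si](CC)(CC)CC)C=C(Br)Br)cc1 | intermediate
13 | [(3S,4S,5E)-4-(tert-butyldimethylsilyloxy)-8-(4-methoxybenzyloxy)-5-methyl-3-(triethylsilyloxy)oct-5-en-1-yn-1-yl]lithium | COc1ccc(COCC/C=C(\C)[C@H](O[Si](C)(C)C(C)(C)C)[C@@H](O[Si](CC)(CC)CC)C#C[Li])cc1 | intermediate (not isolated)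
14 | methyl (4S,5S,6E)-5-(tert-butyldimethylsilyloxy)-9-(4-methoxybenzyloxy)-6-methyl-4-(triethylsilyloxy)non-6-en-2-ynoate | COc1ccc(COCC/C=C(\C)[C@H](O[Si](C)(C)C(C)(C)C)[C@@H](O[Si](CC)(CC)CC)C#CC(=O)OC)cc1 | intermediate
15 | methyl (2E,4S,5S,6E)-2-(diisobutylalumanyl)-5-(tert-butyldimethylsilyloxy)-9-(4-methoxybenzyloxy)-6-methyl-4-(triethylsilyloxy)nona-2,6-dienoate | COc1ccc(COCC/C=C(\C)[C@H](O[Si](C)(C)C(C)(C)C)[C@@H](O[Si](CC)(CC)CC)/C=C(/[Al](CC(C)C)CC(C)C)C(=O)OC)cc1 | intermediate (not isolated)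
16 | methyl (2Z,4S,5S,6E)-5-(tert-butyldimethylsilyloxy)-9-(4-methoxybenzyloxy)-6-methyl-2-[(4,4,5,5-tetramethyl-1,3,2-dioxaborolan-2-yl)methyl]-4-(triethylsilyloxy)nona-2,6-dienoate | COc1ccc(COCC/C=C(\C)[C@H](O[Si](C)(C)C(C)(C)C)[C@@H](O[Si](CC)(CC)CC)/C=C(/CB2OC(C)(C)C(C)(C)O2)C(=O)OC)cc1 | intermediate
17 | but-2-yn-1-ol | CC#CCO | starting material
18 | sodium 2,2-bis(2-methoxyethoxy)-3-methyl-1-oxa-2-aluminacyclopent-3-en-2-uide (cyclic alkenylalanate) | [Na+].CC1=CCO[Al-]1(OCCOC)OCCOC | intermediate (not isolated)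
19 | (2Z)-3-iodobut-2-en-1-ol | C/C(I)=C/CO | intermediate
20 | (2Z)-3-iodobut-2-enal | C/C(I)=C/C=O | intermediate
21 | methyl ester of the open 12,6-hydroxy acid of 22 with O6 bound to Bpin (anti adduct, same configuration at C6–C9 as 22) | COC(=O)C(=C)[C@@H]([C@@H](/C=C(/C)I)OB1OC(C)(C)C(C)(C)O1)[C@H](O[Si](CC)(CC)CC)[C@@H](O[Si](C)(C)C(C)(C)C)/C(C)=C/CCOCc1ccc(OC)cc1 | intermediate (not isolated)
22 | (6S,7S,8S,9S,1(10)E,4Z)-9-(tert-butyldimethylsilyloxy)-4-iodo-3-(4-methoxybenzyloxy)-8-(triethylsilyloxy)-3,4-secogermacra-1(10),4,11(13)-trien-12,6-olide (trans α-methylene-γ-lactone, no C3–C4 bond) | C=C1C(=O)O[C@H](/C=C(/C)I)[C@H]1[C@H](O[Si](CC)(CC)CC)[C@@H](O[Si](C)(C)C(C)(C)C)/C(C)=C/CCOCc2ccc(OC)cc2 | intermediate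
23 | (6S,7R,8S,9S,1(10)E,4Z)-9-(tert-butyldimethylsilyloxy)-8-hydroxy-4-iodo-3-(4-methoxybenzyloxy)-3,4-secogermacra-1(10),4,11(13)-trien-12,6-olide | C=C1C(=O)O[C@H](/C=C(/C)I)[C@H]1[C@H](O)[C@@H](O[Si](C)(C)C(C)(C)C)/C(C)=C/CCOCc2ccc(OC)cc2 | intermediate
24 | (6S,7S,8S,9S,1(10)E,4Z)-9-(tert-butyldimethylsilyloxy)-4-iodo-3-(4-methoxybenzyloxy)-8-(3-methylbutanoyloxy)-3,4-secogermacra-1(10),4,11(13)-trien-12,6-olide | C=C1C(=O)O[C@H](/C=C(/C)I)[C@H]1[C@H](OC(=O)CC(C)C)[C@@H](O[Si](C)(C)C(C)(C)C)/C(C)=C/CCOCc2ccc(OC)cc2 | intermediate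
25 | (1S,6S,7S,8S,9R,10R,4Z)-9-(tert-butyldimethylsilyloxy)-1,10-epoxy-4-iodo-3-(4-methoxybenzyloxy)-8-(3-methylbutanoyloxy)-3,4-secogermacra-4,11(13)-dien-12,6-olide | C=C1C(=O)O[C@H](/C=C(/C)I)[C@H]1[C@H](OC(=O)CC(C)C)[C@@H](O[Si](C)(C)C(C)(C)C)[C@]2(C)O[C@H]2CCOCc3ccc(OC)cc3 | intermediate
26 | (1S,6S,7S,8S,9R,10R,4Z)-9-(tert-butyldimethylsilyloxy)-1,10-epoxy-3-hydroxy-4-iodo-8-(3-methylbutanoyloxy)-3,4-secogermacra-4,11(13)-dien-12,6-olide | C=C1C(=O)O[C@H](/C=C(/C)I)[C@H]1[C@H](OC(=O)CC(C)C)[C@@H](O[Si](C)(C)C(C)(C)C)[C@]2(C)O[C@H]2CCO | intermediate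
27 | (1S,6S,7S,8S,9R,10R,4Z)-9-(tert-butyldimethylsilyloxy)-1,10-epoxy-4-iodo-8-(3-methylbutanoyloxy)-3-oxo-3,4-secogermacra-4,11(13)-dien-12,6-olide (C3 aldehyde) | C=C1C(=O)O[C@H](/C=C(/C)I)[C@H]1[C@H](OC(=O)CC(C)C)[C@@H](O[Si](C)(C)C(C)(C)C)[C@]2(C)O[C@H]2CC=O | intermediate
28 | (1S,6R,7S,8S,9R,10R,4Z)-9-(tert-butyldimethylsilyloxy)-1,10-epoxy-3-hydroxy-8-(3-methylbutanoyloxy)germacra-4,11(13)-dien-12,6-olide (C3 epimers) | C=C1C(=O)O[C@@H]2/C=C(/C)C(O)C[C@@H]3O[C@@]3(C)[C@H](O[Si](C)(C)C(C)(C)C)[C@@H](OC(=O)CC(C)C)[C@@H]12 | intermediate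
29 | (1S,6R,7S,8S,9R,10R,4Z)-9-(tert-butyldimethylsilyloxy)-1,10-epoxy-8-(3-methylbutanoyloxy)-3-oxogermacra-4,11(13)-dien-12,6-olide | C=C1C(=O)O[C@@H]2/C=C(/C)C(=O)C[C@@H]3O[C@@]3(C)[C@H](O[Si](C)(C)C(C)(C)C)[C@@H](OC(=O)CC(C)C)[C@@H]12 | intermediate (key-step precursor)
30 | dienyl oxocarbenium ion: C3=O+ bonded to C10, C1 hydroxyl, C2 methylene, otherwise as 31 | C=C1C(=O)O[C@@H]2/C=C(/C)C3C[C@H](O)[C@](C)([O+]=3)[C@H](O[Si](C)(C)C(C)(C)C)[C@@H](OC(=O)CC(C)C)[C@@H]12 | intermediate (not isolated)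
31 | (1S,6R,7S,8S,9R,10S,4Z)-9-(tert-butyldimethylsilyloxy)-3,10-epoxy-1-hydroxy-8-(3-methylbutanoyloxy)germacra-2,4,11(13)-trien-12,6-olide | C=C1C(=O)O[C@@H]2/C=C(/C)C3=C[C@H](O)[C@](C)(O3)[C@H](O[Si](C)(C)C(C)(C)C)[C@@H](OC(=O)CC(C)C)[C@@H]12 | intermediate (key-step product)
32 | (6R,7S,8S,9R,10R,4Z)-9-(tert-butyldimethylsilyloxy)-3,10-epoxy-8-(3-methylbutanoyloxy)-1-oxogermacra-2,4,11(13)-trien-12,6-olide | C=C1C(=O)O[C@@H]2/C=C(/C)C3=CC(=O)[C@](C)(O3)[C@H](O[Si](C)(C)C(C)(C)C)[C@@H](OC(=O)CC(C)C)[C@@H]12 | intermediate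
33 | lobatin B, (6R,7S,8S,9R,10R,4Z)-3,10-epoxy-9-hydroxy-8-(3-methylbutanoyloxy)-1-oxogermacra-2,4,11(13)-trien-12,6-olide | C=C1C(=O)O[C@@H]2/C=C(/C)C3=CC(=O)[C@](C)(O3)[C@H](O)[C@@H](OC(=O)CC(C)C)[C@@H]12 | target

**Count and risks**

Total step count: 23. Longest linear sequence: 21 steps (steps 1–10 and 13–23, from 1); steps 11–12 make the iodoenal 20.

Steps most likely to fail:

1. Step 21 (bridging cyclisation). The weakly nucleophilic ketone oxygen may lose the race to ionisation at C10 followed by a 1,2-shift from C9 or loss of a C14 proton, or the acid may ionise the allylic C1 carbinol of the product. Fallback, setting out from 28 and coming back at 32: treat the C3 alcohol 28 with catalytic CSA so that the hydroxyl, a far better nucleophile, opens the epoxide at C10 in the same 5-endo sense (the known acid cyclisation of 3,4-epoxy alcohols to 3-hydroxyoxolanes), giving the saturated bridged ether (1S,6R,7S,8S,9R,10S,4Z)-9-(tert-butyldimethylsilyloxy)-3,10-epoxy-1-hydroxy-8-(3-methylbutanoyloxy)germacra-4,11(13)-dien-12,6-olide F1. Dess–Martin oxidation of its C1 hydroxyl gives the bridged oxolan-3-one F2, and dehydrogenation across C2–C3 with IBX in DMSO gives 32.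

2. Step 19 (ring closure). The β,γ-epoxy aldehyde may eliminate to a γ-hydroxy enal or suffer Lewis-acid opening of the epoxide by chromium salts before the slow ten-membered ring closure, and oligomerisation may compete.

3. Step 13 (allylboration). The Z iodoenal may isomerise or the O8 silyl ether may be lost under the Lewis acid, the hindered boronate may react sluggishly, and the facial bias from C8 may be insufficient. Fallback, setting out from 11 and coming back at 22: Morita–Baylis–Hillman reaction of 11 with methyl acrylate (DABCO) gives the adduct F3, and N-bromosuccinimide/Me2S converts it with allylic transposition into the (Z)-2-(bromomethyl)enoate F4. Indium metal in THF–water couples F4 with 20 through a Z-type chair to give the syn hydroxy ester F5, which has C7 as in 22 and C6 epimeric. Me3SnOH hydrolysis gives the hydroxy acid F6, and Mitsunobu lactonisation (PPh3, diisopropyl azodicarboxylate) closes the lactone with inversion at C6 to give 22.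

**Further compounds**

F1 | step 21 | (1S,6R,7S,8S,9R,10S,4Z)-9-(tert-butyldimethylsilyloxy)-3,10-epoxy-1-hydroxy-8-(3-methylbutanoyloxy)germacra-4,11(13)-dien-12,6-olide (C3–H epimers) | C=C1C(=O)O[C@@H]2/C=C(/C)C3C[C@H](O)[C@](C)(O3)[C@H](O[Si](C)(C)C(C)(C)C)[C@@H](OC(=O)CC(C)C)[C@@H]12
F2 | step 21 | (6R,7S,8S,9R,10R,4Z)-9-(tert-butyldimethylsilyloxy)-3,10-epoxy-8-(3-methylbutanoyloxy)-1-oxogermacra-4,11(13)-dien-12,6-olide | C=C1C(=O)O[C@@H]2/C=C(/C)C3CC(=O)[C@](C)(O3)[C@H](O[Si](C)(C)C(C)(C)C)[C@@H](OC(=O)CC(C)C)[C@@H]12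
F3 | step 13 | Morita–Baylis–Hillman adduct of 11: methyl (6E)-5-(tert-butyldimethylsilyloxy)-3-hydroxy-9-(4-methoxybenzyloxy)-6-methyl-2-methylidene-4-(triethylsilyloxy)non-6-enoate (C7 carbinol epimers, C8 and C9 as in 11) | COc1ccc(COCC/C=C(\C)[C@H](O[Si](C)(C)C(C)(C)C)[C@@H](O[Si](CC)(CC)CC)C(O)C(=C)C(=O)OC)cc1
F4 | step 13 | methyl (2Z,4S,5S,6E)-2-(bromomethyl)-5-(tert-butyldimethylsilyloxy)-9-(4-methoxybenzyloxy)-6-methyl-4-(triethylsilyloxy)nona-2,6-dienoate | COc1ccc(COCC/C=C(\C)[C@H](O[Si](C)(C)C(C)(C)C)[C@@H](O[Si](CC)(CC)CC)/C=C(\CBr)C(=O)OC)cc1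
F5 | step 13 | syn hydroxy ester: methyl ester of the open 12,6-hydroxy acid of 22 with the opposite configuration at C6 | COC(=O)C(=C)[C@@H]([C@H](/C=C(/C)I)O)[C@H](O[Si](CC)(CC)CC)[C@@H](O[Si](C)(C)C(C)(C)C)/C(C)=C/CCOCc1ccc(OC)cc1
F6 | step 13 | hydroxy acid of F5 | OC(=O)C(=C)[C@@H]([C@H](/C=C(/C)I)O)[C@H](O[Si](CC)(CC)CC)[C@@H](O[Si](C)(C)C(C)(C)C)/C(C)=C/CCOCc1ccc(OC)cc1
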